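The trans-hydroazulene is traced back to a cis-decalin. The route exploits the aldol-type array C4(OH)–C5(H)–C6(O) that straddles the cyclopentane (C1–C5) and the cycloheptene (C1, C5–C10): it is the footprint of a semipinacol shift. In the all-cis 4,5,6-triol 5-mesylate the equatorial C5–OMs bond lies antiperiplanar to the ring-fusion bond C1–C6, so C1 moves from C6 to C5. One operation contracts cyclohexane C1–C6 to the cyclopentane, expands the cyclohexene to the cycloheptene, sets C5 by inversion and unveils the C6 ketone. The decalin arises from desymmetrised 2-allyl-2-methylcyclohexane-1,3-dione by isopropylation, directed methallylation, ring-closing metathesis and directed dihydroxylation.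

Key step: step 10

Remark on numbering (daucane numbering, kept for the same atoms in every precursor): C1 = quaternary fusion carbon (CH3), C2 = CH–O of the five-membered ring, C3 = CH2, C4 = C(OH)(iPr), C5 = fusion CH, C6 = CH–O of the seven-membered ring, C7 = CH2, C8(CH3)=C9H, C10 = CH2. β is the face of the C1 methyl group and α the opposite face. In the decalins, ring A = C1–C6 and ring B = C1, C6–C10. The target is (1R,2S,4R,5S,6S) in this numbering.

Step 1
Reactants: 1 2-methylcyclohexane-1,3-dione; 2 allyl bromide
Product: 3 2-allyl-2-methylcyclohexane-1,3-dione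
Conditions: aq. NaOH (1 M), rt
Reagents that add atoms: allyl bromide, C=CCBr
Why: C-alkylation of the stabilised enolate of a 2-alkyl-1,3-dione with a reactive allylic halide is the standard entry to the achiral 2,2-disubstituted dione, and no stereocentre is formed.

Step 2
Reactants: 3 2-allyl-2-methylcyclohexane-1,3-dione
Product: 4 (2S,3S)-2-allyl-3-hydroxy-2-methylcyclohexan-1-one
Conditions: baker's yeast (Saccharomyces cerevisiae), sucrose, H2O, 30 °C
Reagents that add atoms: none
Why: Microbial desymmetrisation of a prochiral 2,2-disubstituted 1,3-dione reduces one enantiotopic carbonyl from the methyl-bearing face, which sets C1 and C2 together with the hydroxyl cis to the allyl group (C10) and trans to the methyl group.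

Step 3
Reactants: 4 (2S,3S)-2-allyl-3-hydroxy-2-methylcyclohexan-1-one
Product: 6 (5S,6S)-6-allyl-5-hydroxy-6-methylcyclohex-2-en-1-one, via α-phenylselanyl ketone 5 (not isolated)
Conditions: LDA (2.2 equiv), THF, −78 °C; PhSeBr; then 30% H2O2, pyridine, CH2Cl2, 0 °C to rt
Reagents that add atoms: none
Why: The ketone can enolise only towards C5, so α-selenenylation of the alkoxide–enolate dianion followed by selenoxide syn-elimination should give the C4=C5 enone without touching C1 or C2.

Step 4
Reactants: 6 (5S,6S)-6-allyl-5-hydroxy-6-methylcyclohex-2-en-1-one; 7 isopropylmagnesium chloride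
Product: 9 (5S,6S)-6-allyl-5-hydroxy-3-isopropyl-6-methylcyclohex-2-en-1-one, via selenide 8 (not isolated)
Conditions: iPrMgCl (2.5 equiv), CuBr·SMe2 (10 mol %), THF, −78 to −40 °C; PhSeBr, −78 °C; then 30% H2O2, pyridine, CH2Cl2, 0 °C to rt
Reagents that add atoms: isopropylmagnesium chloride, CC(C)[Mg]Cl
Why: Copper-catalysed conjugate addition places the isopropyl group on C4, the enolate is trapped at C5 anti to it by PhSeBr, and selenoxide syn-elimination towards the cis C4–H restores the enone, so the transient centres at C4 and C5 are erased again.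

Step 5
Reactants: 9 (5S,6S)-6-allyl-5-hydroxy-3-isopropyl-6-methylcyclohex-2-en-1-one; 10 2-methylallylmagnesium chloride
Product: 12 (1S,5S,6S)-6-allyl-3-isopropyl-6-methyl-1-(2-methylallyl)cyclohex-2-ene-1,5-diol, via mixed boronate 11 (not isolated)
Conditions: B(OiPr)3, 2-methylallylMgCl, THF, −78 °C to rt; then 9, toluene, 4 Å MS, rt; aq. NH4Cl
Reagents that add atoms: 2-methylallylmagnesium chloride, CC(=C)C[Mg]Cl
Why: In this hydroxyl-directed allylboration of a β-hydroxy ketone, exchange of one isopropoxide for the C2–OH ties boron to the α face, boron binds the C6 carbonyl, and the methallyl group passes through a bicyclic chair transition state to the α face of C6 (1,2-addition), which makes the C6–OH β (cis to the C1 methyl) and puts the two alkenyl chains cis.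

Step 6
Reactants: 12 (1S,5S,6S)-6-allyl-3-isopropyl-6-methyl-1-(2-methylallyl)cyclohex-2-ene-1,5-diol
Product: 13 (1S,4aS,8aS)-3-isopropyl-6,8a-dimethyl-1,2,4a,5,8,8a-hexahydronaphthalene-1,4a-diol (cis-decalin)
Conditions: second-generation Grubbs catalyst RuCl2(=CHPh)(PCy3)(H2IMes) (3 mol %), CH2Cl2, 40 °C
Reagents that add atoms: none
Why: Ring-closing metathesis of the monosubstituted and the 1,1-disubstituted alkene closes an unstrained cyclohexene with the trisubstituted C8=C9 bond while the hindered C4=C5 alkene stays out, and the cis-disposed chains can give only the cis-decalin.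

Step 7
Reactants: 13 cis-decalin diol; 14 angelic acid ((Z)-2-methylbut-2-enoic acid)
Product: 15 (1S,4aS,8aS)-4a-hydroxy-3-isopropyl-6,8a-dimethyl-1,2,4a,5,8,8a-hexahydronaphthalen-1-yl (Z)-2-methylbut-2-enoate
Conditions: angelic acid, 2,4,6-Cl3C6H2COCl, Et3N, toluene, rt; then 13, 75 °C (no DMAP)
Reagents that add atoms: angelic acid, C/C=C(/C)C(=O)O
Why: Yamaguchi mixed-anhydride esterification without a nucleophilic catalyst acylates the only secondary alcohol (C2–OH) and keeps the Z geometry of the angelate, while the tertiary allylic C6–OH is too hindered to react.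

Step 8
Reactants: 15 C2 angelate of the cis-decalin allylic alcohol
Product: 17 (1S,3R,4S,4aR,8aS)-3,4,4a-trihydroxy-3-isopropyl-6,8a-dimethyl-1,2,3,4,4a,5,8,8a-octahydronaphthalen-1-yl (Z)-2-methylbut-2-enoate (all-cis C4/C5/C6 triol), via osmate ester 16 (not isolated)
Conditions: OsO4 (1.05 equiv), TMEDA, CH2Cl2, −78 °C; then aq. Na2SO3, THF, 60 °C
Reagents that add atoms: osmium tetroxide, O=[Os](=O)(=O)=O
Why: In this Donohoe directed dihydroxylation the OsO4·TMEDA complex is hydrogen-bonded by the pseudoaxial allylic C6–OH and adds suprafacially to the β face of C4=C5, setting C4 (OH β, isopropyl α) and C5 (OH β); C8=C9 sees that hydroxyl only as an equatorial homoallylic group, the angelate alkene is electron-poor, and the α face is shielded by axial C10.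

Step 9
Reactants: 17 all-cis triol
Product: 18 (1S,3R,4S,4aR,8aS)-3,4a-dihydroxy-3-isopropyl-6,8a-dimethyl-4-(methylsulfonyloxy)-1,2,3,4,4a,5,8,8a-octahydronaphthalen-1-yl (Z)-2-methylbut-2-enoate
Conditions: MsCl, Et3N, CH2Cl2, −20 °C
Reagents that add atoms: methanesulfonyl chloride, CS(=O)(=O)Cl
Why: Sulfonylation picks the single secondary, equatorial C5 hydroxyl over the two tertiary ones and touches no stereocentre.

Step 10
Reactants: 18 C5 mesylate of the all-cis triol
Product: 19 (1S,3R,3aR,8aR)-3-hydroxy-3-isopropyl-6,8a-dimethyl-4-oxo-1,2,3,3a,4,5,8,8a-octahydroazulen-1-yl (Z)-2-methylbut-2-enoate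
Conditions: Et3Al (3 equiv), CH2Cl2, −78 to −20 °C; aq. potassium sodium tartrate
Reagents that add atoms: none
Why: Et3Al turns the two tertiary hydroxyls into aluminium alkoxides and, as a Lewis acid, loosens the mesylate, whereupon the C6–O electron pair pushes the C1–C6 σ bond into the rear lobe of the C5–O bond in a concerted 1,2-alkyl shift that leaves C6 as the ketone. This is a pinacol-type (semipinacol) rearrangement of a 2-sulfonyloxy alcohol under Tsuchihashi–Suzuki organoaluminium conditions, the reaction type by which decalin diol monosulfonates are converted into hydroazulenones. No ring is closed end to end: the cyclopentane C1–C2–C3–C4–C5 forms by contraction of ring A (C6 is expelled as the bond C1–C5 replaces C1–C6), and the same shift inserts C5 into ring B, which expands to the cycloheptenone C1–C5–C6–C7–C8–C9–C10. C5 is the only stereocentre made and is set by inversion, C1 arriving with retention on the side opposite the β-mesylate so that H5 ends up trans to the C1 methyl group (trans fusion), while C1, C2 and C4 are spectators and the C6 carbinol centre is erased. The step needs the C1–C6 bond to migrate rather than the C3–C4 bond, which is equally antiperiplanar to the equatorial mesylate in the chair that holds isopropyl, angelate and mesylate equatorial and could be pushed by the C4 alkoxide; the fully substituted C1 is by far the better migrating group than the CH2 carbon C3, and its shift relieves the strain of a bond between two fully substituted carbons. The all-cis triol geometry rules out epoxide closure and hydride shift, and the low temperature, with the product held as a chelated aluminium aldolate, guards against retro-aldol opening and against conjugation of the C8=C9 alkene.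

Step 11
Reactants: 19 β-hydroxy hydroazulenone
Product: 20 (1S,3R,3aS,4S,8aR)-3,4-dihydroxy-3-isopropyl-6,8a-dimethyl-1,2,3,3a,4,5,8,8a-octahydroazulen-1-yl (Z)-2-methylbut-2-enoate
Conditions: Me4NBH(OAc)3, MeCN–AcOH, −20 °C
Reagents that add atoms: none
Why: In the Evans–Saksena directed reduction the C4–OH replaces an acetate on boron and hydride is delivered intramolecularly to the face of the C6 carbonyl that looks towards O4 and C1, which should give the anti-1,3-diol, that is the 6S (α) alcohol, while ester and alkenes stay inert.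

Step 12
Reactants: 20 C4,C6-diol C2-angelate; 14 angelic acid
Product: 21 target, (1S,3R,3aS,4S,8aR)-3-hydroxy-3-isopropyl-6,8a-dimethyl-1,2,3,3a,4,5,8,8a-octahydroazulene-1,4-diyl bis[(Z)-2-methylbut-2-enoate]
Conditions: angelic acid, 2,4,6-Cl3C6H2COCl, Et3N, toluene, rt; then 20, 80 °C (no DMAP)
Reagents that add atoms: angelic acid, C/C=C(/C)C(=O)O
Why: A second stereoretentive Yamaguchi mixed-anhydride esterification acylates the secondary C6–OH while the tertiary C4–OH stays free.

Compound list
1 | 2-methylcyclohexane-1,3-dione | CC1C(=O)CCCC1=O | starting material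
2 | allyl bromide | C=CCBr | starting material
3 | 2-allyl-2-methylcyclohexane-1,3-dione | C=CCC1(C)C(=O)CCCC1=O | intermediate
4 | (2S,3S)-2-allyl-3-hydroxy-2-methylcyclohexan-1-one | C=CC[C@@]1(C)[C@@H](O)CCCC1=O | intermediate
5 | (2S,3S)-2-allyl-3-hydroxy-2-methyl-6-(phenylselanyl)cyclohexan-1-one (epimers at the selenium-bearing carbon) | C=CC[C@@]1(C)[C@@H](O)CCC([Se]c2ccccc2)C1=O | intermediate
6 | (5S,6S)-6-allyl-5-hydroxy-6-methylcyclohex-2-en-1-one | C=CC[C@@]1(C)[C@@H](O)CC=CC1=O | intermediate
7 | isopropylmagnesium chloride | CC(C)[Mg]Cl | starting material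
8 | (2S,3S)-2-allyl-3-hydroxy-5-isopropyl-2-methyl-6-(phenylselanyl)cyclohexan-1-one | C=CC[C@@]1(C)[C@@H](O)CC(C(C)C)C([Se]c2ccccc2)C1=O | intermediate
9 | (5S,6S)-6-allyl-5-hydroxy-3-isopropyl-6-methylcyclohex-2-en-1-one | C=CC[C@@]1(C)[C@@H](O)CC(C(C)C)=CC1=O | intermediate
10 | 2-methylallylmagnesium chloride | CC(=C)C[Mg]Cl | starting material
11 | mixed isopropyl (2-methylallyl)boronate of 9, bound at the C2 oxygen | C=CC[C@@]1(C)[C@@H](OB(CC(C)=C)OC(C)C)CC(C(C)C)=CC1=O | intermediate
12 | (1S,5S,6S)-6-allyl-3-isopropyl-6-methyl-1-(2-methylallyl)cyclohex-2-ene-1,5-diol | C=CC[C@@]1(C)[C@@H](O)CC(C(C)C)=C[C@@]1(O)CC(C)=C | intermediate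
13 | (1S,4aS,8aS)-3-isopropyl-6,8a-dimethyl-1,2,4a,5,8,8a-hexahydronaphthalene-1,4a-diol | C[C@@]12CC=C(C)C[C@]1(O)C=C(C(C)C)C[C@@H]2O | intermediate
14 | angelic acid, (Z)-2-methylbut-2-enoic acid | C/C=C(/C)C(=O)O | starting material
15 | C2 angelate of 13 | C[C@@]12CC=C(C)C[C@]1(O)C=C(C(C)C)C[C@@H]2OC(=O)/C(C)=C\C | intermediate
16 | cyclic C4,C5 osmate ester of 15 (β face), TMEDA complex | C[C@@]12CC=C(C)C[C@]1(O)[C@H]3O[Os](=O)(=O)O[C@@]3(C(C)C)C[C@@H]2OC(=O)/C(C)=C\C.CN(C)CCN(C)C | intermediate
17 | all-cis C4,C5,C6-triol C2-angelate | C[C@@]12CC=C(C)C[C@]1(O)[C@@H](O)[C@](O)(C(C)C)C[C@@H]2OC(=O)/C(C)=C\C | intermediate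
18 | C5 mesylate of 17 | C[C@@]12CC=C(C)C[C@]1(O)[C@@H](OS(C)(=O)=O)[C@](O)(C(C)C)C[C@@H]2OC(=O)/C(C)=C\C | intermediate
19 | trans-fused 4β-hydroxy-6-oxo hydroazulene C2-angelate | O=C1CC(C)=CC[C@@]2(C)[C@@H](OC(=O)/C(C)=C\C)C[C@@](O)(C(C)C)[C@H]12 | intermediate
20 | 4β,6α-diol C2-angelate | O[C@H]1CC(C)=CC[C@@]2(C)[C@@H](OC(=O)/C(C)=C\C)C[C@@](O)(C(C)C)[C@H]12 | intermediate
21 | target CNP0303897.1 | C/C=C(/C)C(=O)O[C@H]1CC(C)=CC[C@@]2(C)[C@@H](OC(=O)/C(C)=C\C)C[C@@](O)(C(C)C)[C@H]12 | target

Total step count: 12. Longest linear sequence: 12 steps (1 to 21).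

Steps most likely to fail

Step 10. The C4 alkoxide may push the C3–C4 bond onto C5 in competition with the wanted C1 shift, or the aldolate may open by retro-aldol cleavage. The fallback sets out from 18 and returns at 19, and it removes one of the two electron donors. The less encumbered tertiary hydroxyl is C4–OH, whose bulkiest neighbour is the isopropyl methine, whereas C6–OH is flanked by quaternary C1. It is capped first with TESOTf and 2,6-lutidine at −78 °C to give the 4-O-triethylsilyl mesylate F1. With only the C6 alkoxide left, Et3Al can trigger only the C1 shift and should give the 4-O-triethylsilyl hydroazulenone F2, in which retro-aldol opening is blocked as well. HF·pyridine then frees 19.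

Step 5. Undirected background addition from the less hindered β face (poor facial selectivity) or sluggish addition to the carbonyl next to the quaternary carbon would lead to the useless trans-decalin series. The fallback sets out from 9 and returns at 12, and it ties the carbon nucleophile covalently to the C2 oxygen. Bromoacetyl bromide and pyridine give the bromoacetate F3. SmI2 (THF, −78 °C) forms the samarium enolate, which can reach C6 only from the α face (intramolecular Reformatsky reaction) and closes the bridged δ-lactone F4 with C7 and C8 in place. MeLi (−78 °C) opens the lactone to the methyl ketone F5, and non-basic methylenation (Zn, CH2Br2, TiCl4) gives 12.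

Step 8. Chemoselectivity may be lost through osmylation of C8=C9, or the isopropyl-flanked alkene may not react at all. The fallback sets out from 15 and returns at 17, and it replaces osmylation by epoxidation with net-retentive opening. VO(acac)2 and t-BuOOH epoxidise only the allylic alkene, syn to the C6–OH, to the β-epoxy alcohol F6. LiBr-catalysed insertion of CO2 (40 bar, NMP, 100 °C; double inversion at C5) converts it into the cis-4,5-cyclic carbonate F7. Brief treatment with K2CO3 in MeOH at 0 °C releases 17.

Further compounds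
F1 | step 10 | 4-O-triethylsilyl ether of mesylate 18 (C6–OH free) | C[C@@]12CC=C(C)C[C@]1(O)[C@@H](OS(C)(=O)=O)[C@](O[Si](CC)(CC)CC)(C(C)C)C[C@@H]2OC(=O)/C(C)=C\C
F2 | step 10 | 4-O-triethylsilyl ether of hydroazulenone 19 | O=C1CC(C)=CC[C@@]2(C)[C@@H](OC(=O)/C(C)=C\C)C[C@@](O[Si](CC)(CC)CC)(C(C)C)[C@H]12
F3 | step 5 | C2 bromoacetate of enone 9 | C=CC[C@@]1(C)[C@@H](OC(=O)CBr)CC(C(C)C)=CC1=O
F4 | step 5 | bridged δ-lactone (O2–C8(=O)–C7–C6) with β C6–OH | C=CC[C@@]1(C)[C@@H]2CC(C(C)C)=C[C@@]1(O)CC(=O)O2
F5 | step 5 | C6-acetonyl diol (methyl ketone at C8) | C=CC[C@@]1(C)[C@@H](O)CC(C(C)C)=C[C@@]1(O)CC(C)=O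
F6 | step 8 | 4β,5β-epoxide of 15 | C[C@@]12CC=C(C)C[C@]1(O)[C@H]3O[C@@]3(C(C)C)C[C@@H]2OC(=O)/C(C)=C\C
F7 | step 8 | cis-4β,5β-cyclic carbonate of 17 | C[C@@]12CC=C(C)C[C@]1(O)[C@H]3OC(=O)O[C@@]3(C(C)C)C[C@@H]2OC(=O)/C(C)=C\C
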